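## The problem

The target is a trans-fused bicyclo[5.3.0]decane (daucane numbering: C1 the methyl-bearing fusion carbon, C2, C3, C4 the isopropyl carbinol, C5 the fusion CH; C6–C10 complete the seven-membered ring). It has seven contiguous stereocentres: C1, C4, C5, C6, C8, C9 and C10. The quaternary carbon C1 cannot be corrected once made, so it must carry the absolute configuration and, through the rigid cyclopentane, set C5 (H trans to the methyl group) and C4 (hydroxyl cis to it); these three must then govern the four centres of the larger ring. On that ring every oxygen (the C6 isovalerate, the C8–C9 epoxide, the C10 acetate) lies on the face of H5 (α below), away from the C1 methyl group (β face). The oxygen functions are fragile: the trisubstituted epoxide beside an acetate opens in acid, two different secondary esters must be placed without exchange, the tertiary C4 hydroxyl dehydrates or undergoes retro-aldol cleavage once C6 is a carbonyl, and a C6 acyloxy group is lost by vinylogous elimination from an 8-en-10-one in base. A short ring construction is possible because C6 and C9 both carry oxygen and face each other across the seven-membered ring with only C7H2–C8(CH3) between them. The oxygen of a C6 aldehyde can therefore be bonded to C9 as a one-atom bridge (a six-membered carbonyl ylide through C9, C10, C1, C5, C6), and C7–C8 can be added as a propene-type two-carbon partner. The catch is facial. In that ylide the C1 methyl group is pseudoaxial and the C4 oxygen flanks C6 on the same side, so the alkene will add from the α face and the bridge oxygen will sit on the β face, opposite to the C6 oxygen of the target; a hydride will likewise attack a C10 ketone anti to the methyl group. The plan therefore uses the bridge to build the ring and to carry the C6 oxygen atom, and sets the configurations at C6 and C10 afterwards.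

## Retrosynthesis

**Acetate and epoxide (31 ⇒ 30 ⇒ 29).** The acetyl C–O bond at C10 and the two C–O bonds of the epoxide are cut first, leading to allylic alcohol 29. The two faces of the C8=C9 bond differ little in crowding, so oxygen delivery from a free 10α-hydroxyl is preferred to an undirected peracid, and acetylation last keeps the acetate out of all earlier steps. The precursor has two stereocentres fewer. The forward steps must give syn oxygen transfer in a cycloheptenol and acylation of a hindered secondary alcohol beside a free tertiary one.

**C10 (29 ⇒ 27 ⇒ 26).** The C10–H bond is cut next, giving enone 26. Hydride should enter C10 anti to the pseudoaxial C1 methyl group, as in reductions of bicyclic ketones flanked by an angular methyl group, so the direct product is the 10β-alcohol 27. One SN2 inversion by an oxygen nucleophile approaching from the same open α face is therefore planned from the start. Epoxidising the enone first and reducing later was set aside, because epoxide and methyl group would then steer the hydride to opposite faces. The forward demand is substitution at an allylic carbinol next to a quaternary carbon.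

**C6 (26 ⇒ 25 ⇒ 24 ⇒ 23 ⇒ 22).** After removal of the isovaleryl group the C6–H bond is cut: alcohol 25 is traced to diketone 24, and 24 through diol 23 to the 6β-alcohol 22. Direct SN2 inversion of 22 was rejected: its hydroxyl is axial, syn to the methyl group and δ to the enone carbonyl, so activation would lead to elimination towards a dienone. Oxidation and reduction keep the oxygen atom delivered by the bridge and erase its configuration. The tertiary 4β-hydroxyl sits on the β side of the C6 carbonyl, so it can deliver hydride there and give the 6α-alcohol. The route thereby no longer depends on the facial course of the ring-forming step. The forward steps must tolerate a tertiary β-hydroxy ketone, so they must be neutral or mildly acidic.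

**Bridge opening (22 ⇒ 20).** Reconnecting C9 to the C6 oxygen and restoring an acetate on C8 gives the bridged ketone 20. The α-alkoxy ketone in 20 is the motif that one-electron reductants cleave; the resulting enolate or ketone then expels the β-acetate, which creates the C8=C9 enone and removes the uncontrolled centre C8 together with C9. Asked of the forward reaction: cleavage of the C9–O bond rather than simple carbonyl reduction, and no over-reduction of the enone.

**Seven-membered ring (20 ⇒ 17 + 18).** C6–C7, C8–C9 and C9–O are cut together. Against the neighbouring two-bond cuts of the ring (discussed under the alternatives), this one leaves a cyclopentane, 17, that already holds C1, C4 and C5, and a commercial enol ester, 18, that brings C7, C8 with its methyl group and a leaving group for the later alkene. A tricyclic ketone is reduced to a monocyclic diazoketone aldehyde. The forward reaction must favour intramolecular ylide formation over intermolecular carbenoid reactions and must join the alkene CH2 to C6; nothing is asked of its facial or exo/endo selectivity.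

**Diazoketone and aldehyde (17 ⇒ 16 ⇒ 15 ⇒ 13 ⇒ 12 ⇒ 11).** The C9–C10 bond is cut to an acid chloride derived from acid 13 and a diazoalkane that supplies C9. The C6 aldehyde is unmasked last (16 ⇒ 17), because a free aldehyde would compete for the diazoalkane. C10 is carried as a dithiane (11) through the organometallic steps and raised to the acid by way of aldehyde 12.

**C4 (11 ⇒ 10 ⇒ 9 ⇒ 8).** The C4–isopropyl bond is cut to ketone 9. The adjacent silyloxymethyl group and the pseudoaxial C1 methyl group both shield the β face, so an isopropyl organometallic should enter from the α face and leave the hydroxyl β.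

**C1 and C5 (8 ⇒ 5 + 6; 5 ⇒ 1 + 2).** The C1–CH3 and C5–C6 bonds are cut: catalytic asymmetric conjugate methylation of enone 5 by 6 sets C1 and hence the absolute configuration. The resulting enolate takes up a one-carbon aldehyde electrophile anti to the bulky dithianyl group, which places the C6 carbon cis to the methyl group. Enone 5 comes from 1 and 2 by addition and hydrolytic transposition.

## Roads not taken

**Alternative 1:** The cut runs through C1–C5 and C6–C7, with a cyclopropane bond C7–C9 as the hidden third bond. A chain carrying a silylated alkyne, the finished C4 carbinol and a methyl-substituted vinylcyclopropane would be closed by [Rh(CO)2Cl]2 in a (5+2) cycloaddition to diene A1, forming both rings at once.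
- Merits: it is the shortest entry to the bicyclic core. The C9=C10 alkene of A1 would allow the C10 oxygen to be introduced by electrophilic oxygen on the open α face (epoxidation, then isomerisation to the 10α-allylic alcohol). That is better than the chosen plan, which needs an inversion at C10.
- Weak points: the quaternary carbon C1 would be formed in the cycloaddition from a fully substituted alkene terminus, at the edge of what this catalyst tolerates. Its configuration relative to C4 would rest on remote induction through a flexible tether. C5 is trigonal in A1 and would have to be set later by protonation next to a C6 carbonyl, where the cis-fused isomer may be favoured.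
- Comparison: the chosen plan is longer, but C1, C5 and C4 are fixed on a cyclopentane by three substrate-controlled steps before the large ring exists.

**Alternative 2:** The cut runs through C7–C8 and C1–C10. A vinylcarbenoid generated by Rh2(S-DOSP)4 would cyclopropanate the enol ether bond of a cyclopentenone-derived diene, and Cope rearrangement of the cis-divinylcyclopropane would give cycloheptadiene A2.
- Merits: the seven-membered ring and the quaternary centre arise in one catalytic, enantioselective step from simple partners. In convergence and in catalyst control of the ring-forming step it is better than the chosen plan.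
- Weak points: A2 has the wrong oxidation pattern for this target. C8 carries an ester that must become a methyl group, C10 is an unactivated CH2 next to a quaternary carbon and would need an α-selective C–H oxidation, C4 is part of a vinylogous ester, and C5 is again trigonal.
- Comparison: the chosen plan brings C8 as a methyl-bearing carbon, C10 with its oxygen and C4/C5 in their final form into the ring-forming step.

**Alternative 3:** The cut runs through C5–C6 and C4–O. A nitrile oxide carrying the C7–C9 vinyl iodide chain would add to the trisubstituted C4=C5 bond of a cyclopentene, anti to the dithianyl group on C1, to give isoxazoline A3. Later steps would unmask the C10 aldehyde, close the seven-membered ring with CrCl2 and catalytic NiCl2, and cleave the N–O bond to a β-hydroxy ketone.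
- Merits: C4–O and C5–C6 are formed cis in one stereospecific step. C6 arrives as a ketone, so no configuration has to be erased and the same hydroxyl-directed reduction applies. Ring closure gives the C8=C9 alkene and the C10 carbinol directly, without bridge opening or diazo chemistry. For C6 this road is more direct than the chosen plan.
- Weak points: the cycloaddition must occur on a hindered alkene next to a quaternary carbon, in competition with dimerisation of the nitrile oxide. The ring closure is a medium-ring cyclisation onto a neopentyl aldehyde with stoichiometric chromium and no control of C10. The vinyl iodide must survive N–O cleavage.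
- Comparison: the chosen plan forms both new C–C bonds of the ring in one intermolecular step from a commercial three-carbon unit and avoids a medium-ring closure.

Key step: step 11

Remark 1: daucane locants are used for all intermediates; "daucane" denotes the carbon skeleton of the target; β is the face of the C1 methyl group, α the face of H5; the ring fusion is trans (H5 α, 1-methyl β) throughout.
Remark 2: C8 of 20 and 21 is drawn as one epimer; either epimer serves, because C8 becomes trigonal in step 12.
Remark 3: in step 2 the ligand antipode is the one that gives the (S)-configured quaternary carbon; which antipode that is must be established on 8.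

Step 1
Reactants: 1 1,3-dithiane; 2 3-ethoxycyclopent-2-en-1-one
Product: 5 3-(1,3-dithian-2-yl)cyclopent-2-en-1-one, via 2-lithio-1,3-dithiane 3 (not isolated), via lithium 1-(1,3-dithian-2-yl)-3-ethoxycyclopent-2-en-1-olate 4 (not isolated)
Conditions: n-BuLi, THF, −30 °C; 2, −78 → 0 °C; then 1 M HCl, rt
Reagents that add atoms: water, O
Why: Stork–Danheiser enone synthesis: 1,2-addition of the lithiated dithiane to the vinylogous ester, then acid hydrolysis with loss of the tertiary hydroxyl, transposes the carbonyl and leaves the masked acyl carbon C10 on the enone β-carbon (future C1). No stereocentre is formed.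

Step 2
Reactants: 5 3-(1,3-dithian-2-yl)cyclopent-2-en-1-one; 6 trimethylaluminium
Product: 8 (2S,3S)-3-(1,3-dithian-2-yl)-2-(hydroxymethyl)-3-methylcyclopentan-1-one, via dimethylaluminium enolate 7 (not isolated)
Conditions: Cu(OTf)2 (2 mol %), chiral phosphoramidite ligand (4 mol %), Et2O, −30 °C; then monomeric CH2O in THF, −78 → −30 °C; aq. potassium sodium tartrate
Reagents that add atoms: formaldehyde, C=O
Why: Copper-catalysed asymmetric conjugate addition of a trialkylaluminium to a β-substituted cyclopentenone creates the quaternary carbon C1 under ligand control. The aluminium enolate then undergoes an aldol reaction with formaldehyde on the face anti to the bulky dithianyl group, so the hydroxymethyl group (C6) is cis to the methyl group.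

Step 3
Reactants: 8 (2S,3S)-3-(1,3-dithian-2-yl)-2-(hydroxymethyl)-3-methylcyclopentan-1-one
Product: 9 (2S,3S)-2-{[tert-butyl(dimethyl)silyl]oxymethyl}-3-(1,3-dithian-2-yl)-3-methylcyclopentan-1-one
Conditions: TBSCl, imidazole, DMF, 0 °C → rt
Reagents that add atoms: tert-butyldimethylsilyl chloride, CC(C)(C)[Si](C)(C)Cl
Why: Silylation of the primary alcohol; it prevents retro-aldol loss of the C6 carbon in the next step and adds bulk on the β face.

Step 4
Reactants: 9 (2S,3S)-2-{[tert-butyl(dimethyl)silyl]oxymethyl}-3-(1,3-dithian-2-yl)-3-methylcyclopentan-1-one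
Product: 10 (1R,2S,3S)-2-{[tert-butyl(dimethyl)silyl]oxymethyl}-3-(1,3-dithian-2-yl)-3-methyl-1-(propan-2-yl)cyclopentan-1-ol
Conditions: i-PrMgCl, anhydrous CeCl3, THF, −78 °C
Reagents that add atoms: isopropylmagnesium chloride, CC(C)[Mg]Cl
Why: Organocerium (Imamoto) addition suppresses enolisation and β-hydride reduction of the hindered ketone. The nucleophile enters anti to the adjacent silyloxymethyl group and to the pseudoaxial C1 methyl group, so the isopropyl group is α and the hydroxyl β (cis to CH2OTBS and methyl).

Step 5
Reactants: 10 (1R,2S,3S)-2-{[tert-butyl(dimethyl)silyl]oxymethyl}-3-(1,3-dithian-2-yl)-3-methyl-1-(propan-2-yl)cyclopentan-1-ol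
Product: 11 triethylsilyl ether of 10, {[(1R,2S,3S)-2-{[tert-butyl(dimethyl)silyl]oxymethyl}-3-(1,3-dithian-2-yl)-3-methyl-1-(propan-2-yl)cyclopentyl]oxy}triethylsilane
Conditions: TESOTf, 2,6-lutidine, CH2Cl2, −78 → 0 °C
Reagents that add atoms: triethylsilyl triflate, CC[Si](CC)(CC)OS(=O)(=O)C(F)(F)F
Why: Silyl triflate silylation of a tertiary alcohol; the ether protects C4–OH during acid chloride formation and keeps the hydroxyl from trapping the ylide in step 11.

Step 6
Reactants: 11 triethylsilyl ether of 10
Product: 12 (1S,2S,3R)-2-{[tert-butyl(dimethyl)silyl]oxymethyl}-1-methyl-3-(propan-2-yl)-3-(triethylsilyloxy)cyclopentane-1-carbaldehyde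
Conditions: MeI, CaCO3, MeCN–H2O (9:1), 40 °C
Reagents that add atoms: water, O
Why: S-Alkylative hydrolysis of the dithioacetal under buffered, near-neutral conditions that spare both silyl ethers; the aldehyde sits on a quaternary carbon and cannot epimerise.

Step 7
Reactants: 12 (1S,2S,3R)-2-{[tert-butyl(dimethyl)silyl]oxymethyl}-1-methyl-3-(propan-2-yl)-3-(triethylsilyloxy)cyclopentane-1-carbaldehyde
Product: 13 (1S,2S,3R)-2-{[tert-butyl(dimethyl)silyl]oxymethyl}-1-methyl-3-(propan-2-yl)-3-(triethylsilyloxy)cyclopentane-1-carboxylic acid
Conditions: NaClO2, NaH2PO4, 2-methylbut-2-ene, t-BuOH–H2O, 0 °C → rt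
Reagents that add atoms: sodium chlorite, [Na+].[O-]Cl=O
Why: Pinnick oxidation of an aldehyde to the acid; the sulfur has been removed in step 6, so nothing else is oxidisable.

Step 8
Reactants: 13 (1S,2S,3R)-2-{[tert-butyl(dimethyl)silyl]oxymethyl}-1-methyl-3-(propan-2-yl)-3-(triethylsilyloxy)cyclopentane-1-carboxylic acid
Product: 15 2-diazo-1-[(1S,2S,3R)-2-{[tert-butyl(dimethyl)silyl]oxymethyl}-1-methyl-3-(propan-2-yl)-3-(triethylsilyloxy)cyclopentyl]ethan-1-one, via acid chloride 14 (not isolated)
Conditions: 1-chloro-N,N,2-trimethylprop-1-en-1-amine, CH2Cl2, 0 °C; then CH2N2 (excess), Et2O, 0 °C → rt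
Reagents that add atoms: diazomethane, C=[N+]=[N-]
Why: Acylation of diazomethane by an acid chloride (first stage of the Arndt–Eistert sequence); the chloride is made under neutral conditions that spare the silyl ethers, and the quaternary α-carbon excludes ketene formation. Diazomethane supplies C9.

Step 9
Reactants: 15 2-diazo-1-[(1S,2S,3R)-2-{[tert-butyl(dimethyl)silyl]oxymethyl}-1-methyl-3-(propan-2-yl)-3-(triethylsilyloxy)cyclopentyl]ethan-1-one
Product: 16 2-diazo-1-[(1S,2S,3R)-2-(hydroxymethyl)-1-methyl-3-(propan-2-yl)-3-(triethylsilyloxy)cyclopentyl]ethan-1-one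
Conditions: TBAF, AcOH (1:1), THF, 0 °C
Reagents that add atoms: none
Why: Fluoride desilylation; the primary TBS ether should be cleaved well before the tertiary TES ether, which is shielded by the isopropyl group and the ring. Buffered fluoride leaves the diazoketone intact.

Step 10
Reactants: 16 2-diazo-1-[(1S,2S,3R)-2-(hydroxymethyl)-1-methyl-3-(propan-2-yl)-3-(triethylsilyloxy)cyclopentyl]ethan-1-one
Product: 17 (1R,2S,5R)-2-(2-diazoacetyl)-2-methyl-5-(propan-2-yl)-5-(triethylsilyloxy)cyclopentane-1-carbaldehyde
Conditions: Dess–Martin periodinane, NaHCO3, CH2Cl2, 0 °C → rt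
Reagents that add atoms: none
Why: Dess–Martin oxidation of a primary alcohol; diazoketones tolerate it. The aldehyde stays trans to the diazoacetyl group, which is also the less crowded arrangement, and is used at once.

Step 11
Reactants: 17 (1R,2S,5R)-2-(2-diazoacetyl)-2-methyl-5-(propan-2-yl)-5-(triethylsilyloxy)cyclopentane-1-carbaldehyde; 18 isopropenyl acetate
Product: 20 8-acetoxy-6β,9β-epoxy-4β-(triethylsilyloxy)daucan-10-one (oxygen bridge from C6 to C9 on the β face; acetoxy group on C8 syn to the bridge), via carbonyl ylide 19 (not isolated)
Conditions: Rh2(OAc)4 (2 mol %), 18 (20 equiv), PhH, 60 °C, slow addition of 17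
Reagents that add atoms: none
Why: Rh2(OAc)4 converts the diazoketone into a rhodium carbenoid at C9, which is captured by a lone pair of the C6 aldehyde oxygen (C9–O bond; closure of the six-membered oxanone ring, trans-fused to the cyclopentane) to give carbonyl ylide 19. The ylide then undergoes an intermolecular 1,3-dipolar (3+2) cycloaddition with 18 that forms C6–C7 and C8–C9 and so closes the oxolane and the seven-membered carbocycle in one event. The closest known reaction type is the tandem carbonyl ylide formation–cycloaddition of δ-carbonyl α-diazoketones with electron-rich alkenes. The selectivity that matters is regiochemistry: C9 is the enolate-like, nucleophilic terminus and C6 the oxocarbenium-like, electrophilic one, so the nucleophilic CH2 of the enol acetate bonds to C6 and the acetoxy-bearing carbon, which takes up the developing positive charge, bonds to C9; the less hindered alkene terminus also meets the more hindered ylide terminus. C6 and C9 are set together by the ylide face that is attacked: the C1 methyl group is pseudoaxial and the C4 silyloxy group flanks C6 on the same β face, so the alkene should add from the α face and place the bridge on the β face. C8 is set by the exo/endo orientation of the alkene, which is not controlled. None of these three configurations reaches the target (C6 is oxidised in step 14; C8 and C9 become trigonal in step 12), so the step has to deliver constitution only. Ylide formation should outrun cyclopropanation of 18 because capture of the carbenoid by the aldehyde is an intramolecular six-ring closure.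

Step 12
Reactants: 20 8-acetoxy-6β,9β-epoxy-4β-(triethylsilyloxy)daucan-10-one
Product: 22 6β-hydroxy-4β-(triethylsilyloxy)dauc-8-en-10-one, via β-acetoxy ketone 21 (not isolated)
Conditions: SmI2 (2.5 equiv), THF–MeOH, −78 °C; then DBU, CH2Cl2, 0 °C → rt
Reagents that add atoms: none
Why: Reductive cleavage of an α-alkoxy ketone by SmI2 breaks the C9–O bond and frees the C6 hydroxyl; methanol protonates the enolate at low temperature so that no enone meets the reductant. E1cB loss of acetic acid then gives the conjugated C8=C9 enone and removes the stereocentres C8 and C9.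

Step 13
Reactants: 22 6β-hydroxy-4β-(triethylsilyloxy)dauc-8-en-10-one
Product: 23 4β,6β-dihydroxydauc-8-en-10-one
Conditions: HF·pyridine, pyridine, THF, 0 °C → rt
Reagents that add atoms: none
Why: Fluoride cleavage of the tertiary silyl ether at a stage with no epoxide and no β-hydroxy ketone; the free 4β-hydroxyl is needed as the directing group in step 15.

Step 14
Reactants: 23 4β,6β-dihydroxydauc-8-en-10-one
Product: 24 4β-hydroxydauc-8-ene-6,10-dione
Conditions: Dess–Martin periodinane, NaHCO3, CH2Cl2, 0 °C
Reagents that add atoms: none
Why: Dess–Martin oxidation of the secondary alcohol only (the tertiary one is inert) under buffered conditions that avoid dehydration or retro-aldol cleavage. It erases the C6 configuration left by the cycloaddition while keeping the oxygen atom delivered by the bridge.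

Step 15
Reactants: 24 4β-hydroxydauc-8-ene-6,10-dione
Product: 25 4β,6α-dihydroxydauc-8-en-10-one
Conditions: Me4NBH(OAc)3, MeCN–AcOH, −30 °C
Reagents that add atoms: none
Why: Evans–Saksena hydroxyl-directed reduction: the borohydride exchanges onto the 4β-hydroxyl and delivers hydride through a chair-like six-membered transition state to the β face of the C6 carbonyl, which gives the 4,6-anti diol (6α-OH). The enone carbonyl has no hydroxyl within reach and is not reduced.

Step 16
Reactants: 25 4β,6α-dihydroxydauc-8-en-10-one
Product: 26 4β-hydroxy-6α-(3-methylbutanoyloxy)dauc-8-en-10-one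
Conditions: isovaleryl chloride, pyridine, DMAP (cat.), CH2Cl2, 0 °C
Reagents that add atoms: 3-methylbutanoyl chloride, CC(C)CC(Cl)=O
Why: Acylation of the equatorial secondary alcohol; the hindered tertiary hydroxyl does not react, and the weak base avoids vinylogous elimination of the new ester.

Step 17
Reactants: 26 4β-hydroxy-6α-(3-methylbutanoyloxy)dauc-8-en-10-one
Product: 27 6α-(3-methylbutanoyloxy)dauc-8-ene-4β,10β-diol
Conditions: NaBH4, CeCl3·7H2O, MeOH, −78 °C
Reagents that add atoms: none
Why: Luche 1,2-reduction of the enone; hydride should attack C10 anti to the pseudoaxial C1 methyl group (Felkin-type approach, as with ketones beside an angular methyl group), so the hydroxyl ends up β. The ester is untouched at this temperature.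

Step 18
Reactants: 27 6α-(3-methylbutanoyloxy)dauc-8-ene-4β,10β-diol
Product: 29 6α-(3-methylbutanoyloxy)dauc-8-ene-4β,10α-diol, via 10α-formate 28 (not isolated)
Conditions: PPh3, DIAD, HCO2H, THF, 0 °C → rt; then K2CO3 (cat.), MeOH, 0 °C
Reagents that add atoms: formic acid, OC=O
Why: Mitsunobu inversion: formate displaces the activated allylic 10β-oxygen from the open α face, along the trajectory that hydride took in step 17; the inversion of carbinols syn to an angular methyl group next to a quaternary carbon is the closest precedent. The formate is then methanolysed far faster than the hindered isovalerate; the tertiary hydroxyl does not take part.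

Step 19
Reactants: 29 6α-(3-methylbutanoyloxy)dauc-8-ene-4β,10α-diol
Product: 30 8α,9α-epoxy-6α-(3-methylbutanoyloxy)daucane-4β,10α-diol
Conditions: VO(acac)2 (5 mol %), t-BuOOH, CH2Cl2, 0 °C → rt
Reagents that add atoms: tert-butyl hydroperoxide, CC(C)(C)OO
Why: Hydroxyl-directed epoxidation of an allylic alcohol: the vanadium alkoxide delivers the peroxide oxygen syn to the 10α-hydroxyl, as is the rule for five- to seven-membered cyclic allylic alcohols, which sets C8 and C9 with the epoxide α. The conditions are neutral and leave the ester untouched.

Step 20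
Reactants: 30 8α,9α-epoxy-6α-(3-methylbutanoyloxy)daucane-4β,10α-diol
Product: 31 10α-acetoxy-8α,9α-epoxy-6α-(3-methylbutanoyloxy)daucan-4β-ol (CNP0137153.1)
Conditions: Ac2O, pyridine, DMAP (cat.), CH2Cl2, 0 °C → rt
Reagents that add atoms: acetic anhydride, CC(=O)OC(C)=O
Why: Nucleophile-catalysed acetylation of the secondary C10 alcohol; the tertiary C4 hydroxyl is too hindered to react, and the epoxide is not exposed to acid.

## Compound list

1 | 1,3-dithiane | C1CSCSC1 | starting material
2 | 3-ethoxycyclopent-2-en-1-one | CCOC1=CC(=O)CC1 | starting material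
3 | 2-lithio-1,3-dithiane | [Li]C1SCCCS1 | intermediate (not isolated)
4 | lithium 1-(1,3-dithian-2-yl)-3-ethoxycyclopent-2-en-1-olate (racemic) | [Li+].[O-]C1(C=C(OCC)CC1)C1SCCCS1 | intermediate (not isolated)
5 | 3-(1,3-dithian-2-yl)cyclopent-2-en-1-one | O=C1CCC(=C1)C1SCCCS1 | intermediate
6 | trimethylaluminium | C[Al](C)C | starting material
7 | dimethylaluminium (S)-3-(1,3-dithian-2-yl)-3-methylcyclopent-1-en-1-olate | C[Al](C)OC1=C[C@](C)(CC1)C1SCCCS1 | intermediate (not isolated)
8 | (2S,3S)-3-(1,3-dithian-2-yl)-2-(hydroxymethyl)-3-methylcyclopentan-1-one | C1(SCCCS1)[C@@]2(C)CCC(=O)[C@@H]2CO | intermediate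
9 | (2S,3S)-2-{[tert-butyl(dimethyl)silyl]oxymethyl}-3-(1,3-dithian-2-yl)-3-methylcyclopentan-1-one | C1(SCCCS1)[C@@]2(C)CCC(=O)[C@@H]2CO[Si](C)(C)C(C)(C)C | intermediate
10 | (1R,2S,3S)-2-{[tert-butyl(dimethyl)silyl]oxymethyl}-3-(1,3-dithian-2-yl)-3-methyl-1-(propan-2-yl)cyclopentan-1-ol | C1(SCCCS1)[C@@]2(C)CC[C@@](O)(C(C)C)[C@@H]2CO[Si](C)(C)C(C)(C)C | intermediate
11 | triethylsilyl ether of 10 | C1(SCCCS1)[C@@]2(C)CC[C@@](O[Si](CC)(CC)CC)(C(C)C)[C@@H]2CO[Si](C)(C)C(C)(C)C | intermediate
12 | (1S,2S,3R)-2-{[tert-butyl(dimethyl)silyl]oxymethyl}-1-methyl-3-(propan-2-yl)-3-(triethylsilyloxy)cyclopentane-1-carbaldehyde | O=C[C@@]1(C)CC[C@@](O[Si](CC)(CC)CC)(C(C)C)[C@@H]1CO[Si](C)(C)C(C)(C)C | intermediate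
13 | (1S,2S,3R)-2-{[tert-butyl(dimethyl)silyl]oxymethyl}-1-methyl-3-(propan-2-yl)-3-(triethylsilyloxy)cyclopentane-1-carboxylic acid | OC(=O)[C@@]1(C)CC[C@@](O[Si](CC)(CC)CC)(C(C)C)[C@@H]1CO[Si](C)(C)C(C)(C)C | intermediate
14 | acid chloride of 13 | ClC(=O)[C@@]1(C)CC[C@@](O[Si](CC)(CC)CC)(C(C)C)[C@@H]1CO[Si](C)(C)C(C)(C)C | intermediate (not isolated)
15 | 2-diazo-1-[(1S,2S,3R)-2-{[tert-butyl(dimethyl)silyl]oxymethyl}-1-methyl-3-(propan-2-yl)-3-(triethylsilyloxy)cyclopentyl]ethan-1-one | [N-]=[N+]=CC(=O)[C@@]1(C)CC[C@@](O[Si](CC)(CC)CC)(C(C)C)[C@@H]1CO[Si](C)(C)C(C)(C)C | intermediate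
16 | 2-diazo-1-[(1S,2S,3R)-2-(hydroxymethyl)-1-methyl-3-(propan-2-yl)-3-(triethylsilyloxy)cyclopentyl]ethan-1-one | [N-]=[N+]=CC(=O)[C@@]1(C)CC[C@@](O[Si](CC)(CC)CC)(C(C)C)[C@@H]1CO | intermediate
17 | (1R,2S,5R)-2-(2-diazoacetyl)-2-methyl-5-(propan-2-yl)-5-(triethylsilyloxy)cyclopentane-1-carbaldehyde | [N-]=[N+]=CC(=O)[C@@]1(C)CC[C@@](O[Si](CC)(CC)CC)(C(C)C)[C@@H]1C=O | intermediate
18 | isopropenyl acetate (prop-1-en-2-yl acetate) | CC(=C)OC(C)=O | starting material
19 | six-membered carbonyl ylide from 17 (C9 carbanion, C6=O+ oxocarbenium, C10 ketone; trans-fused to the cyclopentane) | O=C1[CH-][O+]=C[C@@H]2[C@]1(C)CC[C@@]2(O[Si](CC)(CC)CC)C(C)C | intermediate (not isolated)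
20 | 8-acetoxy-6β,9β-epoxy-4β-(triethylsilyloxy)daucan-10-one (acetoxy syn to the bridge) | O=C1[C@H]2O[C@H](C[C@]2(C)OC(C)=O)[C@@H]2[C@]1(C)CC[C@@]2(O[Si](CC)(CC)CC)C(C)C | intermediate
21 | 8-acetoxy-6β-hydroxy-4β-(triethylsilyloxy)daucan-10-one | O=C1C[C@@](C)(OC(C)=O)C[C@@H](O)[C@@H]2[C@]1(C)CC[C@@]2(O[Si](CC)(CC)CC)C(C)C | intermediate (not isolated)
22 | 6β-hydroxy-4β-(triethylsilyloxy)dauc-8-en-10-one | O=C1C=C(C)C[C@@H](O)[C@@H]2[C@]1(C)CC[C@@]2(O[Si](CC)(CC)CC)C(C)C | intermediate
23 | 4β,6β-dihydroxydauc-8-en-10-one | O=C1C=C(C)C[C@@H](O)[C@@H]2[C@]1(C)CC[C@@]2(O)C(C)C | intermediate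
24 | 4β-hydroxydauc-8-ene-6,10-dione | O=C1C=C(C)CC(=O)[C@@H]2[C@]1(C)CC[C@@]2(O)C(C)C | intermediate
25 | 4β,6α-dihydroxydauc-8-en-10-one | O=C1C=C(C)C[C@H](O)[C@@H]2[C@]1(C)CC[C@@]2(O)C(C)C | intermediate
26 | 4β-hydroxy-6α-(3-methylbutanoyloxy)dauc-8-en-10-one | O=C1C=C(C)C[C@H](OC(=O)CC(C)C)[C@@H]2[C@]1(C)CC[C@@]2(O)C(C)C | intermediate
27 | 6α-(3-methylbutanoyloxy)dauc-8-ene-4β,10β-diol | O[C@H]1C=C(C)C[C@H](OC(=O)CC(C)C)[C@@H]2[C@]1(C)CC[C@@]2(O)C(C)C | intermediate
28 | 10α-formyloxy-6α-(3-methylbutanoyloxy)dauc-8-en-4β-ol | O=CO[C@@H]1C=C(C)C[C@H](OC(=O)CC(C)C)[C@@H]2[C@]1(C)CC[C@@]2(O)C(C)C | intermediate (not isolated)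
29 | 6α-(3-methylbutanoyloxy)dauc-8-ene-4β,10α-diol | O[C@@H]1C=C(C)C[C@H](OC(=O)CC(C)C)[C@@H]2[C@]1(C)CC[C@@]2(O)C(C)C | intermediate
30 | 8α,9α-epoxy-6α-(3-methylbutanoyloxy)daucane-4β,10α-diol | O[C@@H]1[C@@H]2O[C@]2(C)C[C@H](OC(=O)CC(C)C)[C@@H]2[C@]1(C)CC[C@@]2(O)C(C)C | intermediate
31 | 10α-acetoxy-8α,9α-epoxy-6α-(3-methylbutanoyloxy)daucan-4β-ol (CNP0137153.1) | CC(=O)O[C@@H]1[C@@H]2O[C@]2(C)C[C@H](OC(=O)CC(C)C)[C@@H]2[C@]1(C)CC[C@@]2(O)C(C)C | target

## Step count and least certain steps

Total step count: 20. Longest linear sequence: 20 steps (2 → 31; 1, 6 and 18 enter along it).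

**Step 11 (key step).**
- Risk: the weakly nucleophilic enol acetate may not intercept the ylide in time. The carbenoid would then cyclopropanate the enol acetate intermolecularly, or the ylide would dimerise or collapse by hydrogen shift. A smaller risk is addition in the reverse orientation. The facial and exo/endo outcome does not matter.
- Fallback: from 17, use the more nucleophilic enol ether 2-methoxypropene as dipolarophile (same polarity, hence the same regiochemistry) to give 6β,9β-epoxy-8-methoxy-4β-(triethylsilyloxy)daucan-10-one F1. SmI2 cleavage gives 6β-hydroxy-8-methoxy-4β-(triethylsilyloxy)daucan-10-one F2, which loses methanol with DBU in toluene at 60 °C and returns to the route at 22.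

**Step 2.**
- Risk: slow or poorly enantioselective methyl transfer, because the branched, sulfur-bearing β-substituent hinders the enone and can bind copper; and incomplete capture of the weakly nucleophilic aluminium enolate by formaldehyde, or dehydration of the aldol.
- Fallback: separate the two events. From 5, quench the conjugate addition with TMSOTf and isolate (S)-{[3-(1,3-dithian-2-yl)-3-methylcyclopent-1-en-1-yl]oxy}trimethylsilane F3; then hydroxymethylate by a Sc(OTf)3-catalysed Mukaiyama aldol reaction with aqueous formaldehyde, which returns to the route at 8.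

**Step 12.**
- Risk: simple reduction of the hindered ketone or pinacol coupling instead of C9–O cleavage, if the C9–O bond overlaps poorly with the ketyl in the boat-shaped bicycle; and over-reduction of the enone by excess SmI2.
- Fallback: an eliminative opening without electron transfer. From 20, hydrazine gives the hydrazone of 20 F4. KOtBu in DMSO effects Kishner–Leonard elimination (loss of N2, opening of the bridge, cleavage of the acetate) to 4β-(triethylsilyloxy)dauc-9-ene-6β,8-diol F5. Pyridinium chlorochromate, [C5H5NH][CrO3Cl], then oxidises C6 and transposes the tertiary allylic alcohol oxidatively to 4β-(triethylsilyloxy)dauc-8-ene-6,10-dione F6. HF·pyridine returns to the route at 24.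

**Step 15.**
- Risk: slow exchange of the hindered tertiary hydroxyl onto boron, so that undirected hydride attack from the α face (giving the 6β-alcohol again) competes; and acid-promoted dehydration of the tertiary β-hydroxy ketone.
- Fallback: a covalent silicon tether. From 24, chlorodiisopropylsilane and imidazole give 4β-[di(propan-2-yl)silyloxy]dauc-8-ene-6,10-dione F7. SnCl4 at −78 °C triggers intramolecular hydrosilylation of the C6 carbonyl from the β face to the cyclic 4β,6α-[di(propan-2-yl)silanediyl]dioxy-dauc-8-en-10-one F8. HF·pyridine returns to the route at 25.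

**Step 18.**
- Risk: ionisation of the activated allylic, neopentyl-type carbinol instead of clean SN2, leading to attack of formate at C8, 1,4-elimination to a diene, or incomplete activation of a hydroxyl crowded by the C1 methyl group.
- Fallback: reagent-controlled reduction in place of steps 17 and 18. From 26, use the antipode of 2-methyl-CBS-oxazaborolidine that delivers hydride to the β face, with catecholborane at −78 °C, to return to the route at 29.

## Further compounds

F1 | step 11 | 6β,9β-epoxy-8-methoxy-4β-(triethylsilyloxy)daucan-10-one | O=C1[C@H]2O[C@H](C[C@]2(C)OC)[C@@H]2[C@]1(C)CC[C@@]2(O[Si](CC)(CC)CC)C(C)C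
F2 | step 11 | 6β-hydroxy-8-methoxy-4β-(triethylsilyloxy)daucan-10-one | O=C1C[C@@](C)(OC)C[C@@H](O)[C@@H]2[C@]1(C)CC[C@@]2(O[Si](CC)(CC)CC)C(C)C
F3 | step 2 | (S)-{[3-(1,3-dithian-2-yl)-3-methylcyclopent-1-en-1-yl]oxy}trimethylsilane | C[Si](C)(C)OC1=C[C@](C)(CC1)C1SCCCS1
F4 | step 12 | hydrazone of 20 | NN=C1[C@H]2O[C@H](C[C@]2(C)OC(C)=O)[C@@H]2[C@]1(C)CC[C@@]2(O[Si](CC)(CC)CC)C(C)C
F5 | step 12 | 4β-(triethylsilyloxy)dauc-9-ene-6β,8-diol | C1=C[C@@](C)(O)C[C@@H](O)[C@@H]2[C@]1(C)CC[C@@]2(O[Si](CC)(CC)CC)C(C)C
F6 | step 12 | 4β-(triethylsilyloxy)dauc-8-ene-6,10-dione | O=C1C=C(C)CC(=O)[C@@H]2[C@]1(C)CC[C@@]2(O[Si](CC)(CC)CC)C(C)C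
F7 | step 15 | 4β-[di(propan-2-yl)silyloxy]dauc-8-ene-6,10-dione | O=C1C=C(C)CC(=O)[C@@H]2[C@]1(C)CC[C@@]2(O[SiH](C(C)C)C(C)C)C(C)C
F8 | step 15 | 4β,6α-[di(propan-2-yl)silanediyl]dioxy-dauc-8-en-10-one | O=C1C=C(C)C[C@H](O[Si]3(C(C)C)C(C)C)[C@@H]2[C@]1(C)CC[C@@]2(O3)C(C)C
F0 | step 18 | none | none
A1 | alternative 1 | 6-[benzyl(dimethyl)silyl]dauca-5,9-dien-4-ol (hydroazula-5,9-diene with quaternary C1) | C[C@H]1CC([Si](C)(C)Cc2ccccc2)=C2[C@](O)(C(C)C)CC[C@]2(C)C=C1
A2 | alternative 2 | methyl 6-ethoxy-1-methyl-4-oxobicyclo[5.3.0]deca-5,8-diene-8-carboxylate (daucane locants) | COC(=O)C1=CC[C@@]2(C)CCC(=O)C2=C(OCC)C1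
A3 | alternative 3 | cyclopenta-fused isoxazoline with 1,3-dithian-2-yl on C1 and a (Z)-3-iodo-2-methylprop-2-enyl chain on C6 | CC(C)[C@]12CC[C@](C)(C3SCCCS3)[C@H]1C(C/C(C)=C\I)=NO2
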